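The flavan is cut through ring C (O1, C2, C3, C4, C4a, C8a) into two halves of similar size: an ortho-quinone methide carrying O1, C8a, C4a and C4 on ring A, and a ring B styrene whose vinyl group is C2=C3. A chiral Brønsted acid should dehydrate a salicyl alcohol to this oxa-diene and guide its inverse-electron-demand [4+2] cycloaddition, closing ring C and setting C2, the only stereocentre, in one operation. The step exploits the latent 1-oxadiene O1–C8a–C4a–C4 and the nucleophilic, para-oxygenated C2=C3 alkene. The precursors, a silylated 5-(1,1-dimethylallyl)salicyl alcohol and a 6-vinyl-5-prenylchromene silyl ether, arrive fully decorated, so only desilylation follows.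

Key step: step 9

Assumption: 5-bromo-2,4-dihydroxybenzaldehyde and 2-bromo-4,5-dihydroxybenzaldehyde are taken as catalogue compounds.
Assumption: the sense of induction of the chiral acid in step 9 cannot be assigned beforehand; the route is written for the catalyst antipode that delivers 2S.

Step 1
Reactants: 1 5-bromo-2,4-dihydroxybenzaldehyde; 2 chlorotriisopropylsilane
Product: 3 5-bromo-2-hydroxy-4-(triisopropylsilyloxy)benzaldehyde
Conditions: 2 (1.05 equiv), imidazole, CH2Cl2, 0 °C to rt
Reagents that add atoms: chlorotriisopropylsilane, CC(C)[Si](Cl)(C(C)C)C(C)C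
Why: Selective phenol silylation, since the 2-OH is held in a hydrogen bond to the aldehyde and is the poorer nucleophile, so the bulky silyl chloride should take only the 4-OH.

Step 2
Reactants: 3 5-bromo-2-hydroxy-4-(triisopropylsilyloxy)benzaldehyde; 4 prenylboronic acid pinacol ester (4,4,5,5-tetramethyl-2-(3-methylbut-2-en-1-yl)-1,3,2-dioxaborolane)
Product: 5 2-hydroxy-5-(2-methylbut-3-en-2-yl)-4-(triisopropylsilyloxy)benzaldehyde
Conditions: 4 (1.5 equiv), Pd(OAc)2 (3 mol %), bulky dialkylbiarylphosphine chosen for branched selectivity (t-BuXPhos, 2-di-tert-butylphosphino-2',4',6'-triisopropylbiphenyl, as first choice), aq. K3PO4, THF, 40 °C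
Reagents that add atoms: prenylboronic acid pinacol ester, CC(C)=CCB1OC(C)(C)C(C)(C)O1
Why: Ligand-controlled γ-selective (branched) Suzuki–Miyaura coupling of a 3,3-disubstituted allylboronate, in which transmetalation with allyl transposition places palladium on the tertiary carbon and fast reductive elimination should give the aryl–C(CH3)2–CH=CH2 unit exactly at the carbon that carried bromine, so ring A regiochemistry is not in question.

Step 3
Reactants: 5 2-hydroxy-5-(2-methylbut-3-en-2-yl)-4-(triisopropylsilyloxy)benzaldehyde
Product: 6 2-(hydroxymethyl)-4-(2-methylbut-3-en-2-yl)-5-(triisopropylsilyloxy)phenol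
Conditions: NaBH4, THF/MeOH, 0 °C; pH 7 buffer work-up
Reagents that add atoms: none
Why: Chemoselective borohydride reduction of the aldehyde to the benzylic alcohol, with the alkene and the silyl ether inert and a neutral work-up protecting the acid-sensitive salicyl alcohol.

Step 4
Reactants: 7 2-bromo-4,5-dihydroxybenzaldehyde; 8 3-chloro-3-methylbut-1-yne
Product: 9 2-bromo-5-hydroxy-4-[(2-methylbut-3-yn-2-yl)oxy]benzaldehyde
Conditions: 8 (1.2 equiv), K2CO3 (1.1 equiv), KI (cat.), acetone, 55 °C
Reagents that add atoms: 3-chloro-3-methylbut-1-yne, C#CC(C)(C)Cl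
Why: Williamson-type O-alkylation with a tertiary propargylic chloride, in which the 4-OH para to the aldehyde is the more acidic phenol and should be alkylated in preference to the 5-OH when about one equivalent of base is used.

Step 5
Reactants: 9 2-bromo-5-hydroxy-4-[(2-methylbut-3-yn-2-yl)oxy]benzaldehyde; 2 chlorotriisopropylsilane
Product: 10 2-bromo-4-[(2-methylbut-3-yn-2-yl)oxy]-5-(triisopropylsilyloxy)benzaldehyde
Conditions: 2 (1.2 equiv), imidazole, DMF, rt
Reagents that add atoms: chlorotriisopropylsilane, CC(C)[Si](Cl)(C(C)C)C(C)C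
Why: Standard silylation of the one remaining phenol, which gives a base-stable and heat-stable ether that is removed by fluoride at the end.

Step 6
Reactants: 10 2-bromo-4-[(2-methylbut-3-yn-2-yl)oxy]-5-(triisopropylsilyloxy)benzaldehyde
Product: 11 5-bromo-2,2-dimethyl-8-(triisopropylsilyloxy)-2H-chromene-6-carbaldehyde
Conditions: N,N-diethylaniline, 180 °C, argon
Reagents that add atoms: none
Why: Thermal aryl propargyl ether to 2,2-dimethyl-2H-chromene rearrangement (aromatic propargyl Claisen rearrangement, then 1,5-hydrogen shift and oxa-6π electrocyclisation), for which only one ortho position of the ether is free (C3 of the benzaldehyde, next to the bromine-bearing carbon), so the pyran ring can form in one direction only.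

Step 7
Reactants: 11 5-bromo-2,2-dimethyl-8-(triisopropylsilyloxy)-2H-chromene-6-carbaldehyde; 12 methyltriphenylphosphonium bromide
Product: 13 [(5-bromo-6-ethenyl-2,2-dimethyl-2H-chromen-8-yl)oxy]triisopropylsilane
Conditions: 12, KOtBu, THF, 0 °C to rt
Reagents that add atoms: methyltriphenylphosphonium bromide, C[P+](c1ccccc1)(c1ccccc1)c1ccccc1.[Br-]
Why: Wittig methylenation of a non-enolisable aryl aldehyde, which removes the aldehyde before the allylzinc reagent of the next step is used.

Step 8
Reactants: 13 [(5-bromo-6-ethenyl-2,2-dimethyl-2H-chromen-8-yl)oxy]triisopropylsilane; 14 prenyl bromide (1-bromo-3-methylbut-2-ene)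
Product: 15 {[6-ethenyl-2,2-dimethyl-5-(3-methylbut-2-en-1-yl)-2H-chromen-8-yl]oxy}triisopropylsilane
Conditions: 14, Zn dust, LiCl, THF, rt (gives prenylzinc bromide); then 13, Pd(OAc)2 (2 mol %), CPhos (2-dicyclohexylphosphino-2',6'-bis(dimethylamino)biphenyl, 4 mol %), THF, rt
Reagents that add atoms: prenyl bromide (used as prenylzinc bromide), CC(C)=CCBr
Why: Linear-selective Negishi coupling of a prenylzinc halide with an aryl bromide, in which reductive elimination from the primary σ-allyl palladium species should give the 3-methylbut-2-enyl arene, at a temperature where the vinyl and chromene alkenes do not enter Heck chemistry.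

Step 9
Reactants: 6 2-(hydroxymethyl)-4-(2-methylbut-3-en-2-yl)-5-(triisopropylsilyloxy)phenol; 15 {[6-ethenyl-2,2-dimethyl-5-(3-methylbut-2-en-1-yl)-2H-chromen-8-yl]oxy}triisopropylsilane
Product: 17 (2S)-2-[2,2-dimethyl-5-(3-methylbut-2-en-1-yl)-8-(triisopropylsilyloxy)-2H-chromen-6-yl]-6-(2-methylbut-3-en-2-yl)-7-(triisopropylsilyloxy)chromane, via ortho-quinone methide 16 (not isolated)
Conditions: 15 (1.0 equiv), confined chiral imidodiphosphoric acid HN[P(=O)(O2Ar*)]2 with O2Ar* = 3,3'-bis(2,4,6-triethylphenyl)-1,1'-binaphthalene-2,2'-diolate (5 mol %, used as whichever enantiomer delivers 2S), 5 Å molecular sieves, toluene, 0 °C; 6 (1.3 equiv) added slowly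
Reagents that add atoms: none
Why: Proposed new method: the chiral acid protonates the benzylic hydroxyl of 6 and, after loss of water, holds ortho-quinone methide 16 by a hydrogen bond (in the limit as a hydroxybenzyl cation paired with the chiral anion) while the terminal CH2 of styrene 15 adds to the exocyclic methylene (C4–C3) and the phenolic oxygen closes on the developing benzylic centre (O1–C2), a concerted but asynchronous inverse-electron-demand oxa-[4+2] cycloaddition whose closest known relatives are the chiral phosphoric acid catalysed cycloadditions of ortho-quinone methides from ortho-hydroxybenzyl alcohols with hydroxystyrenes and vinylindoles and the confined-acid catalysed intramolecular variant with unactivated alkenes, the new element being enantiocontrol with a methylene quinone methide and a styrene that offers no hydrogen-bond donor. Ring C is closed by intermolecular [4+2] annulation, which in the stepwise limit is a 6-endo-trig capture of the C2 cation by O1. C2, the only stereocentre, is set when O1 bonds to one face of the styrene carbon inside the confined pocket of the chiral anion, so it is catalyst-controlled and the choice of catalyst antipode fixes 2S. The 2-aryl (not 3-aryl) regiochemistry follows from the polarity match between the electrophilic methylene and the nucleophilic terminal carbon of the para-oxygenated styrene. The step also needs chemoselectivity against Friedel–Crafts self-condensation and against the three other alkenes, which the substrates secure because the 1,1-dimethylallyl group blocks the activated ring A position para to the phenol, the bulky silyloxy group shields the position between the two oxygens, the chromene alkene is hindered by its gem-dimethyl group and the neighbouring prenyl chain, the prenyl and 1,1-dimethylallyl alkenes are far less nucleophilic than the styrene, and both phenols that could add to the quinone methide are silylated.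

Step 10
Reactants: 17 (2S)-2-[2,2-dimethyl-5-(3-methylbut-2-en-1-yl)-8-(triisopropylsilyloxy)-2H-chromen-6-yl]-6-(2-methylbut-3-en-2-yl)-7-(triisopropylsilyloxy)chromane
Product: 18 Kazinol H, (2S)-2-[8-hydroxy-2,2-dimethyl-5-(3-methylbut-2-en-1-yl)-2H-chromen-6-yl]-6-(2-methylbut-3-en-2-yl)chroman-7-ol
Conditions: Bu4NF (2.5 equiv), AcOH (2.5 equiv), THF, 0 °C to rt
Reagents that add atoms: none
Why: Fluoride-mediated cleavage of both aryl silyl ethers, buffered with acetic acid so that neither free phenoxide nor strong acid meets the ortho-(1,1-dimethylallyl)phenol and the chromene, and leaving C2 untouched.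

Compound list
1 | 5-bromo-2,4-dihydroxybenzaldehyde | O=Cc1cc(Br)c(O)cc1O | starting material
2 | chlorotriisopropylsilane | CC(C)[Si](Cl)(C(C)C)C(C)C | starting material
3 | 5-bromo-2-hydroxy-4-(triisopropylsilyloxy)benzaldehyde | O=Cc1cc(Br)c(O[Si](C(C)C)(C(C)C)C(C)C)cc1O | intermediate
4 | prenylboronic acid pinacol ester | CC(C)=CCB1OC(C)(C)C(C)(C)O1 | starting material
5 | 2-hydroxy-5-(2-methylbut-3-en-2-yl)-4-(triisopropylsilyloxy)benzaldehyde | C=CC(C)(C)c1cc(C=O)c(O)cc1O[Si](C(C)C)(C(C)C)C(C)C | intermediate
6 | 2-(hydroxymethyl)-4-(2-methylbut-3-en-2-yl)-5-(triisopropylsilyloxy)phenol | C=CC(C)(C)c1cc(CO)c(O)cc1O[Si](C(C)C)(C(C)C)C(C)C | intermediate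
7 | 2-bromo-4,5-dihydroxybenzaldehyde | O=Cc1cc(O)c(O)cc1Br | starting material
8 | 3-chloro-3-methylbut-1-yne | C#CC(C)(C)Cl | starting material
9 | 2-bromo-5-hydroxy-4-[(2-methylbut-3-yn-2-yl)oxy]benzaldehyde | O=Cc1cc(O)c(OC(C)(C)C#C)cc1Br | intermediate
10 | 2-bromo-4-[(2-methylbut-3-yn-2-yl)oxy]-5-(triisopropylsilyloxy)benzaldehyde | O=Cc1cc(O[Si](C(C)C)(C(C)C)C(C)C)c(OC(C)(C)C#C)cc1Br | intermediate
11 | 5-bromo-2,2-dimethyl-8-(triisopropylsilyloxy)-2H-chromene-6-carbaldehyde | O=Cc1cc(O[Si](C(C)C)(C(C)C)C(C)C)c2OC(C)(C)C=Cc2c1Br | intermediate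
12 | methyltriphenylphosphonium bromide | C[P+](c1ccccc1)(c1ccccc1)c1ccccc1.[Br-] | starting material
13 | [(5-bromo-6-ethenyl-2,2-dimethyl-2H-chromen-8-yl)oxy]triisopropylsilane | C=Cc1cc(O[Si](C(C)C)(C(C)C)C(C)C)c2OC(C)(C)C=Cc2c1Br | intermediate
14 | prenyl bromide | CC(C)=CCBr | starting material
15 | {[6-ethenyl-2,2-dimethyl-5-(3-methylbut-2-en-1-yl)-2H-chromen-8-yl]oxy}triisopropylsilane | C=Cc1cc(O[Si](C(C)C)(C(C)C)C(C)C)c2OC(C)(C)C=Cc2c1CC=C(C)C | intermediate
16 | 6-methylidene-4-(2-methylbut-3-en-2-yl)-3-(triisopropylsilyloxy)cyclohexa-2,4-dien-1-one (ortho-quinone methide, not isolated) | C=C1C(=O)C=C(O[Si](C(C)C)(C(C)C)C(C)C)C(C(C)(C)C=C)=C1 | intermediate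
17 | (2S)-2-[2,2-dimethyl-5-(3-methylbut-2-en-1-yl)-8-(triisopropylsilyloxy)-2H-chromen-6-yl]-6-(2-methylbut-3-en-2-yl)-7-(triisopropylsilyloxy)chromane | C=CC(C)(C)c1cc2c(cc1O[Si](C(C)C)(C(C)C)C(C)C)O[C@H](c1cc(O[Si](C(C)C)(C(C)C)C(C)C)c3c(c1CC=C(C)C)C=CC(C)(C)O3)CC2 | intermediate
18 | Kazinol H | C=CC(C)(C)c1cc2c(cc1O)O[C@H](c1cc(O)c3c(c1CC=C(C)C)C=CC(C)(C)O3)CC2 | target

Total step count: 10. Longest linear sequence: 7 steps (steps 4 to 10, from 7).

Steps most likely to fail

1. Step 9 (proposed new method). The chiral anion may not discriminate the two faces of a styrene that has no hydrogen-bonding handle. Acid-induced reopening of the C2–O1 bond may erode enantiopurity, and cationic oligomerisation of the electron-rich styrene may compete. The fallback uses known chemistry, sets out from 6 and 15 and comes back at 18. Heating 6 with 15 without a chiral catalyst (o-xylene, 140 °C, or catalytic diphenyl phosphate at rt) is the long-known thermal or acid-triggered ortho-quinone methide/styrene cycloaddition via 16 and should give the racemic bis-silyl flavan F1. Desilylation under the conditions of step 10 should give racemic Kazinol H F2, which is resolved by preparative HPLC on an amylose tris(3,5-dimethylphenylcarbamate) stationary phase, the 2S enantiomer being 18.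

2. Step 2. The allyl ligand may slip to its linear form before reductive elimination at the hindered tertiary terminus, giving the linear prenyl arene. Protodeboronation and slow oxidative addition to the electron-rich bromide are further risks. The fallback sets out from 15 and comes back at 18, with the 1,1-dimethylallyl group made last by aromatic Claisen rearrangement instead of cross-coupling. Commercial 2,4-dihydroxybenzaldehyde is alkylated at its non-chelated 4-OH with prenyl bromide 14 (K2CO3, acetone) to 2-hydroxy-4-(prenyloxy)benzaldehyde F3, which NaBH4 reduces to 2-hydroxy-4-(prenyloxy)benzyl alcohol F4. Under the conditions of step 9, F4 should give the prenyloxy ortho-quinone methide F5, which adds to 15 to give the (2S)-7-prenyloxyflavan F6. Heating F6 in N,N-diethylaniline at 180 °C should move the allyl unit with transposition to C6, the ortho position away from O1, giving the mono-silyl 7-hydroxy-6-(1,1-dimethylallyl)flavan F7. Desilylation as in step 10 then gives 18.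

3. Step 8. Transmetalation and reductive elimination at the doubly ortho-substituted bromide may be slow, allowing hydrodebromination or partial branched coupling. The fallback sets out from 13 and comes back at 15, replacing the catalytic cross-coupling with polar allylation of an aryl anion. Bromine–lithium exchange (n-BuLi, Et2O, −78 °C, as for ortho-bromostyrene itself) should give the aryllithium F8. Treatment with CuBr·SMe2 and prenyl bromide 14 should then give 15 by SN2 allylation at the primary carbon.

Further compounds
F1 | step 9 | racemic 2-[2,2-dimethyl-5-(3-methylbut-2-en-1-yl)-8-(triisopropylsilyloxy)-2H-chromen-6-yl]-6-(2-methylbut-3-en-2-yl)-7-(triisopropylsilyloxy)chromane | C=CC(C)(C)c1cc2c(cc1O[Si](C(C)C)(C(C)C)C(C)C)OC(c1cc(O[Si](C(C)C)(C(C)C)C(C)C)c3c(c1CC=C(C)C)C=CC(C)(C)O3)CC2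
F2 | step 9 | racemic Kazinol H | C=CC(C)(C)c1cc2c(cc1O)OC(c1cc(O)c3c(c1CC=C(C)C)C=CC(C)(C)O3)CC2
F3 | step 2 | 2-hydroxy-4-[(3-methylbut-2-en-1-yl)oxy]benzaldehyde | O=Cc1ccc(OCC=C(C)C)cc1O
F4 | step 2 | 2-(hydroxymethyl)-5-[(3-methylbut-2-en-1-yl)oxy]phenol | OCc1ccc(OCC=C(C)C)cc1O
F5 | step 2 | 6-methylidene-3-[(3-methylbut-2-en-1-yl)oxy]cyclohexa-2,4-dien-1-one (not isolated) | C=C1C=CC(OCC=C(C)C)=CC1=O
F6 | step 2 | (2S)-2-[2,2-dimethyl-5-(3-methylbut-2-en-1-yl)-8-(triisopropylsilyloxy)-2H-chromen-6-yl]-7-[(3-methylbut-2-en-1-yl)oxy]chromane | CC(C)=CCOc1ccc2c(c1)O[C@H](c1cc(O[Si](C(C)C)(C(C)C)C(C)C)c3c(c1CC=C(C)C)C=CC(C)(C)O3)CC2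
F7 | step 2 | (2S)-2-[2,2-dimethyl-5-(3-methylbut-2-en-1-yl)-8-(triisopropylsilyloxy)-2H-chromen-6-yl]-6-(2-methylbut-3-en-2-yl)chroman-7-ol | C=CC(C)(C)c1cc2c(cc1O)O[C@H](c1cc(O[Si](C(C)C)(C(C)C)C(C)C)c3c(c1CC=C(C)C)C=CC(C)(C)O3)CC2
F8 | step 8 | [6-ethenyl-2,2-dimethyl-8-(triisopropylsilyloxy)-2H-chromen-5-yl]lithium (not isolated) | C=Cc1cc(O[Si](C(C)C)(C(C)C)C(C)C)c2OC(C)(C)C=Cc2c1[Li]
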